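The data are calculated with made-up constants.

Read the flask at 12 h by asking what reagent the target step has to work with. I assume the second substrate takes one reagent each, quickly (a pre-equilibrium), so 0.129 M is the free reagent: reagent charged minus second substrate charged.

all flasks: solid substrate 0.099 M
- larch: reagent 0.21 M; second substrate 0.0198 M; run made earlier
- maple: reagent 0.33 M; second substrate 0.0198 M; run made earlier
- cedar: reagent 0.149 M; second substrate 0.0099 M; run made earlier
- flask: reagent 0.149 M; second substrate 0.0198 M; time 12 h

- larch (time / h: solid substrate / %, target / %): 1.00: 94.4, 4.1; 2.00: 88.4, 6.9; 3.00: 87.5, 7.1; 4.00: 84.9, 9.5; 5.00: 83.7, 10.7; 6.00: 82.6, 10.9; 8.00: 81.7, 12.3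
- maple (time / h: solid substrate / %, target / %): 0.500: 95.3, 3.7; 0.833: 94.7, 3.7; 1.33: 93.2, 6.2; 2.00: 85.5, 10.0; 3.00: 82.1, 11.7; 5.00: 79.4, 16.6; 8.00: 77.6, 20.3
- cedar (time / h: solid substrate / %, target / %): 0.667: 96.8, 3.3; 2.00: 89.5, 5.0; 3.00: 88.0, 5.6; 5.00: 84.4, 7.7; 8.00: 84.6, 11.0

(standard deviation of a reading: 1 percentage point)

- as a solid, counted per litre of solution: solid substrate
- the earlier runs were read with a standard deviation of 1 percentage point
- at the start none of the solid substrate is in solution
- what has only dissolved of solid substrate counts as not reacted
- starting material means what is dissolved; the solid is not counted in it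
- the reaction counts as stopped when no species that holds the solid substrate changes by six tenths of a point or more over the second half of the time

1. at 12 h, what has stopped the reaction, if anything has (for what has run out or reacted, a solid counts together with what of it has only dissolved) (the reagent has run out first / it is still moving / all of the solid substrate has reacted / forward and back rates have come level)
2. part of the solid substrate that has turned into other species by 12 h (what has only dissolved does not count)
3. amount of target at 12 h, in percent of the solid substrate charged
4. amount of starting material at 12 h, in percent of the solid substrate charged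

In the maple run, with 0.310 M free, target first formed at 0.0740 h⁻¹ of the charge. The larch run, with 0.190 M free, managed 0.0410 h⁻¹. The rates stand at 1.80 to one and the free reagent at 1.63 to one, so I scale the start by free reagent. That factor of 0.416 gives this flask 0.0308 h⁻¹.

What slows it is target going back, as the rate fades towards a ceiling. Last readings per free reagent are 0.647 M⁻¹ in larch and 0.654 M⁻¹ in maple, so I carry 0.651 M⁻¹. Cedar's last reading, 11.0%, lies 2 percentage points above this, with a scatter of 1 point.

My ceiling for this flask is 8.41%, which at the starting rate takes 2.73 h. The rate therefore falls by a factor 0.111 by half-time and 0.0123 by the end. That leaves 0.83 points for the second half. By the test in the notes that counts as still moving, so still moving is my call for this flask. Conversion equals target, and starting material is the mean gap in the last readings, 4.17%.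

The forecast gave 14% target, 14.5% conversion and 4.5% starting material, “so it is still moving”.

The flask gives: forward and back rates have come level, with conversion 8.72%, target 8.72% and starting material 5.45%.

    starting material + reagent ⇌ target (K = 13.0 M⁻¹, k = 0.520 M⁻¹ min⁻¹)
    solid substrate ⇌ starting material, rate k2*(cs2 - [starting material]) while solid is left; crystals form when [starting material] > cs2 (solubility = 5.40 mM, k = 0.0270 min⁻¹)
    second substrate + reagent ⇌ second product (K = 55.0 M⁻¹, k = 0.910 M⁻¹ min⁻¹)

Against my 8.41%, the flask holds 8.72% target, and 83% of its reagent is still unbound, where free reagent counted 86.7%. The flask's largest change over the second half was 0.33 points against my 0.83 points, so it counts as level where I had it still moving. Now take the neighbour flask charged with 0.089 M reagent: its free reagent is 0.0692 M, which times 0.651 M⁻¹ gives 4.50%, and that neighbour flask stands at 4.86% target.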